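**Assumptions (one line):** 2‑bromoresorcinol and (S)‑3‑buten‑2‑ol are bought commercially. The target is (3R), as encoded in the SMILES (C3 priorities: CH2O > aryl > CH2Ar).

## Retrosynthetic overview
1. The two prenyl groups (C8 and C3′) come last, from the two Ar–Br handles by Li/Br exchange and Cu‑catalysed prenylation. They are added late because an earlier ozonolysis would cleave them.
2. The chroman C2–O1 bond is closed by an intramolecular Mitsunobu reaction of a 2,3‑diarylpropanol.
3. The C3 stereocentre and the C3–aryl(B) bond form together in one aromatic Claisen [3,3] rearrangement. It transfers chirality from the carbinol of an (R)‑aryl 1‑methylallyl ether (made from (S)‑3‑buten‑2‑ol) to the benzylic carbon. Ozonolysis then unmasks the CH2OH (C2).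
4. The A‑ring allyl group is made by an earlier, ordinary Claisen rearrangement. Both aryl units come from one mono‑MOM 2‑bromoresorcinol, where Br blocks one ortho position and marks the later prenyl site.

## Route

**Step 1**
Reactants: 1 (2‑bromoresorcinol, 2 equiv), 2 (MOMCl, 1 equiv)
Product: 3 (2‑bromo‑3‑(methoxymethoxy)phenol)
Conditions: i‑Pr2NEt, CH2Cl2, 0 → 25 °C
Reagents that add atoms: MOMCl, ClCOC
Why: 1 is a symmetrical diol, so mono‑MOM protection gives a single regioisomer, and excess diol suppresses bis‑protection.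

**Step 2**
Reactants: 3, 4 (allyl bromide)
Product: 5 (1‑(allyloxy)‑2‑bromo‑3‑(methoxymethoxy)benzene)
Conditions: K2CO3, acetone, 56 °C
Reagents that add atoms: allyl bromide, C=CCBr
Why: Williamson etherification of the only free phenol.

**Step 3**
Reactants: 5, 6 (Ac2O)
Product: 7 (2‑allyl‑6‑bromo‑5‑(methoxymethoxy)phenyl acetate)
Conditions: PhNEt2, 190 °C, 1 h; then Ac2O, DMAP, 25 °C (one pot)
Reagents that add atoms: acetic anhydride, CC(=O)OC(C)=O
Why: an aromatic Claisen rearrangement can only reach the free ortho carbon because Br blocks the other. The acetate then marks this phenol (the future O1) for later selective release.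

**Step 4**
Reactants: 3, 8 ((S)‑but‑3‑en‑2‑ol)
Product: 9 ((R)‑1‑(but‑3‑en‑2‑yloxy)‑2‑bromo‑3‑(methoxymethoxy)benzene)
Conditions: PPh3, DIAD, THF, 0 → 25 °C
Reagents that add atoms: none
Why: Mitsunobu etherification of the acidic phenol proceeds with clean SN2 inversion, so (S)‑alcohol gives (R)‑ether. This fixes the carbinol configuration that is later transferred.

**Step 5**
Reactants: 9 (2.5 equiv), 7 (1 equiv)
Product: 10 ((R,E)‑2‑[4‑(2‑bromo‑3‑MOMO‑phenoxy)pent‑2‑en‑1‑yl]‑6‑bromo‑5‑MOMO‑phenyl acetate)
Conditions: Hoveyda–Grubbs II (5 mol%), CH2Cl2, 40 °C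
Reagents that add atoms: none (ethylene is lost)
Why: cross‑metathesis of a terminal allylarene with a terminal allylic ether gives the (E)‑1,2‑disubstituted alkene needed for a chair Claisen transition state. The stereocentre is untouched.

**Step 6**
Reactant: 10
Product: 11 ((E)‑propenyl phenol with C3 set; 2′‑OH free)
Conditions: PhNEt2, 185 °C, sealed tube or microwave, 1 h
Reagents that add atoms: none
Why: aromatic Claisen [3,3] rearrangement of the E‑allyl aryl ether through a chair transition state with the methyl group equatorial. The aryl–C3 bond forms on the face of the breaking C–O bond, so the (R)‑carbinol gives the (3S) benzylic centre. Br forces bond formation at the single free ortho carbon (C1′).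

**Step 7**
Reactants: 11, 2 (MOMCl)
Product: 12 (2′‑OMOM derivative)
Conditions: i‑Pr2NEt, CH2Cl2, 0 → 25 °C
Reagents that add atoms: MOMCl, ClCOC
Why: the new phenol is masked so that it cannot form a dihydrobenzofuran in the ring closure, and so it is stable to the lithiation later. The A‑ring acetate survives these mild basic conditions.

**Step 8**
Reactants: 12, 13 (ozone)
Product: 14 ((R)‑2,3‑diarylpropan‑1‑ol, A‑ring O1 still acetylated)
Conditions: O3, CH2Cl2/MeOH, −78 °C; then NaBH4, −78 → 0 °C
Reagents that add atoms: ozone, O=[O+][O-] (its oxygen becomes the CH2OH oxygen); NaBH4 adds only hydride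
Why: ozonolysis cleaves the only alkene, which is possible because no prenyl groups are present yet. In‑situ reduction keeps the epimerisable α‑aryl aldehyde short‑lived, so C3 is not racemised.

**Step 9**
Reactant: 14
Product: 15 (free A‑ring phenol O1 and primary alcohol)
Conditions: K2CO3, MeOH, 25 °C
Reagents that add atoms: none
Why: methanolysis of the aryl acetate (partly already cleaved by NaBH4) releases only O1, leaving the MOM ethers and aryl bromides intact.

**Step 10**
Reactant: 15
Product: 16 ((3R)‑8,3′‑dibromo‑7,2′,4′‑tris(MOM‑oxy)isoflavan)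
Conditions: PPh3, DIAD, THF (0.01 M), 0 → 25 °C
Reagents that add atoms: none
Why: intramolecular Mitsunobu closure (6‑exo) of the acidic ortho‑bromophenol onto the primary alcohol forms the chroman. The reacting carbon is not stereogenic, so C3 is unaffected.

**Step 11**
Reactants: 16, 17 (prenyl bromide)
Product: 18 (tris‑MOM, bis‑prenyl isoflavan)
Conditions: t‑BuLi (4.4 equiv), THF, −78 °C, 30 min; then CuBr·SMe2 (0.2 equiv), prenyl bromide (3.5 equiv), −78 → 0 °C
Reagents that add atoms: prenyl bromide, CC(C)=CCBr
Why: Li/Br exchange gives aryllithiums, each flanked by two oxygens. Cu catalysis favours SN2 over SN2′ coupling, so normal prenyl groups form at exactly C8 and C3′.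

**Step 12**
Reactant: 18
Product: 19 (kanzonol X)
Conditions: ZnBr2, n‑PrSH, CH2Cl2, 0 → 25 °C
Reagents that add atoms: none
Why: mild Lewis‑acid/thiol cleavage of the three aryl MOM ethers avoids acid‑promoted cyclisation of the o‑prenylphenols and leaves C3 untouched.

## Compound list
1 | 2‑bromobenzene‑1,3‑diol | Oc1cccc(O)c1Br | starting material
2 | chloromethyl methyl ether | ClCOC | starting material (reagent)
3 | 2‑bromo‑3‑(methoxymethoxy)phenol | COCOc1cccc(O)c1Br | intermediate
4 | allyl bromide | C=CCBr | starting material (reagent)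
5 | 1‑(allyloxy)‑2‑bromo‑3‑(methoxymethoxy)benzene | C=CCOc1cccc(OCOC)c1Br | intermediate
6 | acetic anhydride | CC(=O)OC(C)=O | starting material (reagent)
7 | 2‑allyl‑6‑bromo‑5‑(methoxymethoxy)phenyl acetate | CC(=O)Oc1c(CC=C)ccc(OCOC)c1Br | intermediate
8 | (S)‑but‑3‑en‑2‑ol | C[C@@H](C=C)O | starting material (chiral pool)
9 | (R)‑1‑(but‑3‑en‑2‑yloxy)‑2‑bromo‑3‑(methoxymethoxy)benzene | C[C@@H](Oc1cccc(OCOC)c1Br)C=C | intermediate
10 | cross‑metathesis product ((R,E)‑allylic aryl ether) | C[C@@H](Oc1cccc(OCOC)c1Br)/C=C/Cc1ccc(OCOC)c(Br)c1OC(C)=O | intermediate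
11 | Claisen product (2′‑OH, (E)‑propenyl) | Oc1c(Br)c(OCOC)ccc1[C@@H](Cc1ccc(OCOC)c(Br)c1OC(C)=O)/C=C/C | intermediate
12 | 2′‑O‑MOM Claisen product | COCOc1c(Br)c(OCOC)ccc1[C@@H](Cc1ccc(OCOC)c(Br)c1OC(C)=O)/C=C/C | intermediate
13 | ozone | O=[O+][O-] | starting material (reagent)
14 | (R)‑2,3‑diarylpropanol, A‑ring acetate | COCOc1c(Br)c(OCOC)ccc1[C@@H](Cc1ccc(OCOC)c(Br)c1OC(C)=O)CO | intermediate
15 | (R)‑2,3‑diarylpropanol, A‑ring phenol | COCOc1c(Br)c(OCOC)ccc1[C@@H](Cc1ccc(OCOC)c(Br)c1O)CO | intermediate
16 | (3R)‑8,3′‑dibromo‑7,2′,4′‑tris(MOM‑oxy)isoflavan | COCOc1c(Br)c(OCOC)ccc1[C@@H]1COc2c(Br)c(OCOC)ccc2C1 | intermediate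
17 | prenyl bromide | CC(C)=CCBr | starting material (reagent)
18 | (3R)‑8,3′‑diprenyl‑7,2′,4′‑tris(MOM‑oxy)isoflavan | COCOc1c(CC=C(C)C)c(OCOC)ccc1[C@@H]1COc2c(CC=C(C)C)c(OCOC)ccc2C1 | intermediate
19 | kanzonol X | CC(C)=CCc1c(O)ccc([C@@H]2COc3c(ccc(O)c3CC=C(C)C)C2)c1O | target

**Total steps:** 12. **Longest linear sequence:** 11 (1 → 3 → 5 → 7 → 10 → 11 → 12 → 14 → 15 → 16 → 18 → 19).

## Three steps most likely to fail
1. **Step 6 (chirality‑transferring Claisen).** Any Z‑alkene from step 5, thermal C3 erosion, or cyclisation of the o‑allylphenol lowers ee or yield.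
   Fallback: replace the [3,3] with a Cu‑catalysed anti‑SN2′ arylation. Convert the (S)‑allylic alcohol (from 7 and 8) to its carbonate and treat it with the aryl Grignard of 1‑iodo‑3‑bromo‑2,4‑bis(MOM‑oxy)benzene.
2. **Step 11 (double Li/Br exchange and prenylation).** Incomplete exchange, SN2′ reverse‑prenyl products, or prenyl‑bromide metathesis with the aryllithium can lower the yield.
   Fallback: install allyl groups instead (ArLi + allyl bromide, which has no SN2′ problem), then convert both to prenyl by cross‑metathesis with 2‑methyl‑2‑butene.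
3. **Step 5 (cross‑metathesis).** Ru–H isomerisation of the allylic aryl ether, allylarene homodimerisation, or poor E/Z selectivity can occur.
   Fallback: build the (E)‑allylic alcohol from (S)‑3‑butyn‑2‑ol instead. Alkylate its dianion with the A‑ring benzylic bromide, reduce with Red‑Al to the E‑alkene, then do the Mitsunobu with 3.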